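The route disconnects the O1–C2 and C1'–C2' bonds of the chromanone at the same time. C2 of ring B (the oxygen heterocycle) is quaternary and carries O1, a methyl group and the C1' methylene, which is the imprint of a phenol adding to a 1,1-disubstituted alkene. A chiral catalyst of divalent palladium closes ring B by this addition and fixes C2. Because the C1'–Pd species so formed has no β-hydrogen, it couples with but-3-en-2-one before it collapses. The precursor is a 2-(3-methylbut-3-enyl)phenol that already holds the C7 bromine and the C6 oxygen as a silyl ether; the C4 carbonyl and the tertiary carbinol follow afterwards.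

Key step: step 6

Remark on numbering: chroman numbering (O1, C2, C3, C4, C4a, C5–C8, C8a; side chain C1'–C4') is used throughout, ring A being the benzene ring and ring B the oxygen heterocycle.

Assumption: the (S,S)-ligand is expected to give the (2S)-enone 9, by analogy with related 2-(3-methylbut-3-enyl)phenols; should the sense of induction prove opposite, its mirror image is used and nothing else changes.

Remark on descriptors: C2 is S in 9 and R in 10–14 only because C3 outranks C1' once the side-chain alkene is saturated; the spatial arrangement is the same throughout.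

Step 1
Reactants: 1 4-bromo-2,5-dimethoxybenzaldehyde
Product: 2 4-bromo-2,5-dihydroxybenzaldehyde
Conditions: BBr3 (3.5 equiv), CH2Cl2, −78 °C to rt; then H2O
Reagents that add atoms: none
Why: Lewis acid ether cleavage, in which BBr3 complexes each aryl methyl ether and bromide removes the methyl group by SN2, while the aldehyde and the aryl bromide are inert and the borate esters hydrolyse on work-up.

Step 2
Reactants: 2 4-bromo-2,5-dihydroxybenzaldehyde
Product: 3 4-bromo-2-hydroxy-5-(triisopropylsilyloxy)benzaldehyde
Conditions: TIPSCl (1.05 equiv), imidazole (2.2 equiv), DMF, 0 °C to rt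
Reagents that add atoms: triisopropylsilyl chloride, CC(C)[Si](Cl)(C(C)C)C(C)C
Why: Selective phenol silylation, since the C2 hydroxyl is held in a hydrogen bond to the formyl oxygen and is much less nucleophilic, so one equivalent of the bulky silyl chloride should react only at the free C5 hydroxyl.

Step 3
Reactants: 3 4-bromo-2-hydroxy-5-(triisopropylsilyloxy)benzaldehyde; 4 acetonylidenetriphenylphosphorane
Product: 5 (E)-4-[4-bromo-2-hydroxy-5-(triisopropylsilyloxy)phenyl]but-3-en-2-one
Conditions: toluene, 80 °C
Reagents that add atoms: none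
Why: Wittig reaction with a stabilised ylide, which is too weakly basic to be quenched by the phenol and should deliver the E-enone.

Step 4
Reactants: 5 (E)-4-[4-bromo-2-hydroxy-5-(triisopropylsilyloxy)phenyl]but-3-en-2-one
Product: 6 4-[4-bromo-2-hydroxy-5-(triisopropylsilyloxy)phenyl]butan-2-one
Conditions: H2 (5 bar), RhCl(PPh3)3 (5 mol %), toluene/EtOH 1:1, 40 °C
Reagents that add atoms: none
Why: Homogeneous catalytic hydrogenation at RhCl(PPh3)3 saturates the conjugated C=C bond while leaving the ketone, the silyl ether and the aryl bromide alone, the last of which heterogeneous palladium would endanger.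

Step 5
Reactants: 6 4-[4-bromo-2-hydroxy-5-(triisopropylsilyloxy)phenyl]butan-2-one
Product: 7 5-bromo-2-(3-methylbut-3-en-1-yl)-4-(triisopropylsilyloxy)phenol
Conditions: Ph3PCH3Br (3.5 equiv), NaN(SiMe3)2 (3.3 equiv), THF, 0 °C to rt
Reagents that add atoms: methyltriphenylphosphonium bromide, C[P+](c1ccccc1)(c1ccccc1)c1ccccc1.[Br-]
Why: Wittig methylenation with excess ylide, in which the first equivalent only deprotonates the phenol (keeping 6 in its open keto form), the remainder converts the methyl ketone into the 1,1-disubstituted alkene, and the alkoxide-free ylide spares the aryl silyl ether and the aryl bromide.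

Step 6
Reactants: 7 5-bromo-2-(3-methylbut-3-en-1-yl)-4-(triisopropylsilyloxy)phenol; 8 but-3-en-2-one
Product: 9 (E)-5-[(2S)-7-bromo-2-methyl-6-(triisopropylsilyloxy)chroman-2-yl]pent-3-en-2-one
Conditions: Pd(OCOCF3)2 (10 mol %), (S,S)-Bn-BOXAX [(S)-axial 2,2'-bis((4S)-4-benzyl-4,5-dihydrooxazol-2-yl)-1,1'-binaphthyl] (20 mol %), p-benzoquinone (4 equiv), 8 (5 equiv), CH2Cl2, rt
Reagents that add atoms: none
Why: Divalent palladium carrying the chiral bis(oxazoline) binds the 1,1-disubstituted alkene of 7 and the phenol oxygen attacks its internal carbon (O1–C2); the neopentyl-type C1'–Pd species has no β-hydrogen because C2 is quaternary, so it persists until it inserts but-3-en-2-one (C1'–C2'), after which β-hydride elimination releases the enone and p-benzoquinone returns zerovalent palladium to the divalent state. The closest known reaction type is the enantioselective domino Wacker–Heck cyclisation of 2-(3-methylbut-3-enyl)phenols with acrylates or vinyl ketones under Pd(OCOCF3)2, a BOXAX ligand and p-benzoquinone. Ring B closes in the 6-exo-trig mode. The C2 stereocentre is set by the ligand, which distinguishes the two faces of the prochiral alkene in the oxypalladation, and no later step touches it. The step needs alkene activation to win over oxidative addition into C7–Br, which the phosphine-free catalyst, room temperature and fast reoxidation of zerovalent palladium should secure, and it needs ring A to survive the quinone, which the silyl ether on the para oxygen secures. The E geometry follows from syn β-hydride elimination placing the acetyl group and C1' trans.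

Step 7
Reactants: 9 (E)-5-[(2S)-7-bromo-2-methyl-6-(triisopropylsilyloxy)chroman-2-yl]pent-3-en-2-one
Product: 10 5-[(2R)-7-bromo-2-methyl-6-(triisopropylsilyloxy)chroman-2-yl]pentan-2-one
Conditions: H2 (5 bar), RhCl(PPh3)3 (10 mol %), toluene/EtOH 1:1, rt
Reagents that add atoms: none
Why: Homogeneous catalytic hydrogenation of the enone C=C bond, chemoselective over the ketone and the C7–Br bond and without effect on C2.

Step 8
Reactants: 10 5-[(2R)-7-bromo-2-methyl-6-(triisopropylsilyloxy)chroman-2-yl]pentan-2-one
Product: 11 5-[(2R)-7-bromo-2-methyl-6-(triisopropylsilyloxy)chroman-2-yl]-2-methylpentan-2-ol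
Conditions: MeMgBr (3 equiv), THF, −78 to 0 °C; then aq. NH4Cl
Reagents that add atoms: methylmagnesium bromide, C[Mg]Br
Why: Grignard 1,2-addition to the unhindered methyl ketone gives the tertiary carbinol, since MeMgBr does not exchange with the aryl bromide at low temperature and the hindered aryl silyl ether resists it.

Step 9
Reactants: 11 5-[(2R)-7-bromo-2-methyl-6-(triisopropylsilyloxy)chroman-2-yl]-2-methylpentan-2-ol
Product: 13 (2R)-7-bromo-2-(4-hydroxy-4-methylpentyl)-2-methyl-6-(triisopropylsilyloxy)chroman-4-one, via C4 tert-butyl peroxide 12 (not isolated)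
Conditions: Mn(OAc)3·2H2O (0.2 equiv), tBuOOH (5 equiv, in decane), 3 Å MS, EtOAc, rt
Reagents that add atoms: tert-butyl hydroperoxide, CC(C)(C)OO
Why: Radical benzylic C–H oxidation with trivalent manganese and tert-butyl hydroperoxide, a known way from chromans to chroman-4-ones, in which C4 holds the only benzylic hydrogens (C2 has none next to O1), the C4 radical is capped as peroxide 12 and loss of tert-butanol gives the ketone, while the tertiary alcohol and the silyl-capped ring A should stay intact under these neutral conditions.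

Step 10
Reactants: 13 (2R)-7-bromo-2-(4-hydroxy-4-methylpentyl)-2-methyl-6-(triisopropylsilyloxy)chroman-4-one
Product: 14 (2R)-7-bromo-6-hydroxy-2-(4-hydroxy-4-methylpentyl)-2-methylchroman-4-one
Conditions: Bu4NF (1.2 equiv), AcOH (1.5 equiv), THF, 0 °C
Reagents that add atoms: none
Why: Fluoride desilylation of the aryl silyl ether, buffered with acetic acid so that the medium stays non-basic, the β-aryloxy ketone cannot open by retro-oxa-Michael reaction and C2 is not scrambled.

Compound list
1 | 4-bromo-2,5-dimethoxybenzaldehyde | COc1cc(Br)c(OC)cc1C=O | starting material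
2 | 4-bromo-2,5-dihydroxybenzaldehyde | O=Cc1cc(O)c(Br)cc1O | intermediate
3 | 4-bromo-2-hydroxy-5-(triisopropylsilyloxy)benzaldehyde | O=Cc1cc(O[Si](C(C)C)(C(C)C)C(C)C)c(Br)cc1O | intermediate
4 | acetonylidenetriphenylphosphorane | CC(=O)C=P(c1ccccc1)(c1ccccc1)c1ccccc1 | starting material
5 | (E)-4-[4-bromo-2-hydroxy-5-(triisopropylsilyloxy)phenyl]but-3-en-2-one | CC(=O)/C=C/c1cc(O[Si](C(C)C)(C(C)C)C(C)C)c(Br)cc1O | intermediate
6 | 4-[4-bromo-2-hydroxy-5-(triisopropylsilyloxy)phenyl]butan-2-one | CC(=O)CCc1cc(O[Si](C(C)C)(C(C)C)C(C)C)c(Br)cc1O | intermediate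
7 | 5-bromo-2-(3-methylbut-3-en-1-yl)-4-(triisopropylsilyloxy)phenol | C=C(C)CCc1cc(O[Si](C(C)C)(C(C)C)C(C)C)c(Br)cc1O | intermediate
8 | but-3-en-2-one | C=CC(C)=O | starting material
9 | (E)-5-[(2S)-7-bromo-2-methyl-6-(triisopropylsilyloxy)chroman-2-yl]pent-3-en-2-one | CC(=O)/C=C/C[C@]1(C)CCc2cc(O[Si](C(C)C)(C(C)C)C(C)C)c(Br)cc2O1 | intermediate
10 | 5-[(2R)-7-bromo-2-methyl-6-(triisopropylsilyloxy)chroman-2-yl]pentan-2-one | CC(=O)CCC[C@]1(C)CCc2cc(O[Si](C(C)C)(C(C)C)C(C)C)c(Br)cc2O1 | intermediate
11 | 5-[(2R)-7-bromo-2-methyl-6-(triisopropylsilyloxy)chroman-2-yl]-2-methylpentan-2-ol | CC(C)(O)CCC[C@]1(C)CCc2cc(O[Si](C(C)C)(C(C)C)C(C)C)c(Br)cc2O1 | intermediate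
12 | 5-[(2R)-7-bromo-4-(tert-butylperoxy)-2-methyl-6-(triisopropylsilyloxy)chroman-2-yl]-2-methylpentan-2-ol, mixture of C4 epimers | CC(C)(O)CCC[C@]1(C)CC(OOC(C)(C)C)c2cc(O[Si](C(C)C)(C(C)C)C(C)C)c(Br)cc2O1 | intermediate (not isolated)
13 | (2R)-7-bromo-2-(4-hydroxy-4-methylpentyl)-2-methyl-6-(triisopropylsilyloxy)chroman-4-one | CC(C)(O)CCC[C@]1(C)CC(=O)c2cc(O[Si](C(C)C)(C(C)C)C(C)C)c(Br)cc2O1 | intermediate
14 | (2R)-7-bromo-6-hydroxy-2-(4-hydroxy-4-methylpentyl)-2-methylchroman-4-one | CC(C)(O)CCC[C@]1(C)CC(=O)c2cc(O)c(Br)cc2O1 | target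

Total step count: 10
Longest linear sequence: 10 steps (1 to 14)

Steps most likely to fail

Step 6. The hindered C1'–Pd intermediate may take up the enone too slowly, so that catalyst decay, oligomerisation of the enone or insertion of zerovalent palladium into C7–Br overtakes turnover. The fallback sets out from 7 and replaces the Heck termination by carbonylative capture, a known domino oxypalladation–carbonylation of this phenol class. Pd(OCOCF3)2, (S,S)-Bn-BOXAX, p-benzoquinone, CO (1 bar) and MeOH at rt should give methyl 2-[(2S)-7-bromo-2-methyl-6-(triisopropylsilyloxy)chroman-2-yl]acetate F1. Reduction with iBu2AlH in CH2Cl2 at −78 °C should give 2-[(2S)-7-bromo-2-methyl-6-(triisopropylsilyloxy)chroman-2-yl]acetaldehyde F2. F2 is used crude, because a base could open ring B, and is olefinated with phosphorane 4 in CH2Cl2 at rt, which rejoins the route at 9.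

Step 9. O1 and the C6 silyloxy group are para to each other, so ring A is a masked hydroquinone. The oxidation may therefore turn to ring A with loss of the silyl group, or it may stall before the ketone. The fallback sets out from 11 and installs the C4 oxygen in stages. DDQ in refluxing benzene should dehydrogenate C3–C4 to 5-[(2R)-7-bromo-2-methyl-6-(triisopropylsilyloxy)-2H-chromen-2-yl]-2-methylpentan-2-ol F3. Mukaiyama hydration (Co(acac)2, PhSiH3, O2, iPrOH, then reductive work-up) should place the hydroxyl at benzylic C4 and give (2R)-7-bromo-2-(4-hydroxy-4-methylpentyl)-2-methyl-6-(triisopropylsilyloxy)chroman-4-ol F4 as a mixture of C4 epimers. Dess–Martin periodinane in CH2Cl2 then oxidises only the secondary alcohol and rejoins the route at 13.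

Step 7. Hydrogen uptake at the electron-poor C2'=C3' bond beside the neopentyl centre may be sluggish, and forcing it may bring hydrogenolysis of C7–Br or reduction of the ketone. The fallback sets out from 9 and reverses the order of the two operations. MeMgBr with CeCl3 in THF at −78 °C should add 1,2 to the enone and give (E)-5-[(2S)-7-bromo-2-methyl-6-(triisopropylsilyloxy)chroman-2-yl]-2-methylpent-3-en-2-ol F5. The now isolated alkene is reduced with diimide (TsNHNH2, NaOAc, DME/H2O, reflux), which cannot touch the C–Br bond, and the route is rejoined at 11.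

Further compounds
F1 | step 6 | methyl 2-[(2S)-7-bromo-2-methyl-6-(triisopropylsilyloxy)chroman-2-yl]acetate | COC(=O)C[C@]1(C)CCc2cc(O[Si](C(C)C)(C(C)C)C(C)C)c(Br)cc2O1
F2 | step 6 | 2-[(2S)-7-bromo-2-methyl-6-(triisopropylsilyloxy)chroman-2-yl]acetaldehyde | O=CC[C@]1(C)CCc2cc(O[Si](C(C)C)(C(C)C)C(C)C)c(Br)cc2O1
F3 | step 9 | 5-[(2R)-7-bromo-2-methyl-6-(triisopropylsilyloxy)-2H-chromen-2-yl]-2-methylpentan-2-ol | CC(C)(O)CCC[C@]1(C)C=Cc2cc(O[Si](C(C)C)(C(C)C)C(C)C)c(Br)cc2O1
F4 | step 9 | (2R)-7-bromo-2-(4-hydroxy-4-methylpentyl)-2-methyl-6-(triisopropylsilyloxy)chroman-4-ol, mixture of C4 epimers | CC(C)(O)CCC[C@]1(C)CC(O)c2cc(O[Si](C(C)C)(C(C)C)C(C)C)c(Br)cc2O1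
F5 | step 7 | (E)-5-[(2S)-7-bromo-2-methyl-6-(triisopropylsilyloxy)chroman-2-yl]-2-methylpent-3-en-2-ol | CC(C)(O)/C=C/C[C@]1(C)CCc2cc(O[Si](C(C)C)(C(C)C)C(C)C)c(Br)cc2O1
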